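**Retrosynthetic overview**

1. Locants follow 1H-isochromene (O2, C1, C3, C4, C4a, C5 to C8, C8a). The last bonds made are the C6–O ester (acid chloride), the oxirane (Shi epoxidation of an E-propenyl group) and the pyran bond O2–C3 (6-endo oxa-Michael closure of the C1 alkoxide onto a C4a-alkynyl enone, which comes from Vilsmeier haloformylation and Sonogashira coupling of a cyclohexane-1,3-dione).
2. Key disconnection: C6–C7 and C5–C4a are cut together. The carbocycle is made first, in one flask, by a double Claisen condensation ([4+2]) of a lactic-acid-derived β-keto thioester (C7–C8–C8a–C4a) with an acetyl donor (C5–C6).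
3. Enabling feature: in the carbocycle C4a–C5–C6–C7–C8–C8a the atoms C4a, C6 and C8 carry oxygen or are sp2 and alternate with C5 and C8a around the quaternary carbinol C7. At the triketone level this ring is the Cs-symmetric 2-oxy-2-methylcyclohexane-1,3,5-trione (mirror plane through C7 and C4a), in which C6 and C8 are enantiotopic.
4. The key step therefore needs no stereocontrol; C6 and C7 are set together afterwards by one desymmetrizing asymmetric transfer hydrogenation.
5. Ring order: carbocycle (step 2), pyran (step 8), oxirane (step 10).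

Key step: step 2

Assumption: (3E)-pent-3-en-1-yne is taken as commercial, and the sense of induction in step 3 is taken from the aryl ketone model of the catalyst with the quaternary C7 in the place of the aryl group (if the real sense is opposite, the (S,S) complex is used).

**Route**

Step 1
Reactants: 1 (2S)-2-(benzyloxy)propanoic acid; 2 2,2-dimethyl-1,3-dioxane-4,6-dione (Meldrum's acid)
Product: 4 S-tert-butyl (4S)-4-(benzyloxy)-3-oxopentanethioate, via acyl Meldrum's acid 3 (not isolated)
Conditions: DCC, DMAP, CH2Cl2, 0 °C to rt; then t-BuSH, toluene, 80 °C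
Reagents that add atoms: 2-methylpropane-2-thiol (CC(C)(C)S)
Why: C-acylation of Meldrum's acid followed by thermal loss of acetone and CO2 to an acylketene that the thiol traps is a standard β-keto (thio)ester synthesis, and the lactate stereocentre need not survive because step 2 makes this carbon trigonal.

Step 2
Reactants: 4 S-tert-butyl (4S)-4-(benzyloxy)-3-oxopentanethioate; 5 1-acetylimidazole
Product: 7 2-(benzyloxy)-2-methylcyclohexane-1,3,5-trione, via acyclic diketo thioester 6 (not isolated)
Conditions: LiN(i-Pr)2 (2.2 equiv), THF, −78 to −30 °C; 5, −78 °C; then LiN(SiMe3)2 (1.5 equiv), −78 to 40 °C; 1 M HCl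
Reagents that add atoms: none
Why: Two equivalents of amide base give the 1,3-dianion of 4, whose γ-carbon (the future C7, bearing CH3 and OBn) is C-acylated by 5 to the diketo thioester 6 (C6–C7 bond); a further equivalent of base enolizes the new methyl ketone, and its carbon (C5) attacks the thioester carbonyl (C4a) with loss of tert-butanethiolate (C5–C4a bond). The closest known reaction types are the γ-acylation of β-keto ester dianions and the Dieckmann closure of δ-keto esters to cyclohexane-1,3-diones; the ring closes in a 6-(enolendo)-exo-trig mode. No stereocentre survives the step, because the quaternary carbon of racemic 6 becomes the prochiral C7 of the Cs-symmetric trione 7, so nothing has to be controlled here and configuration is decided in step 3. The selectivities needed are C- over O-acylation and Claisen closure over lactonization or retro-Claisen cleavage. They should be secured by the carbanion character of the dianion γ-carbon, by the thioester as the only acyl group that can lose a leaving group in a six-membered closure, by the quaternary C7 that blocks the usual 4-hydroxy-2-pyranone outlet, and by the irreversible formation of the vinylogous acid anion of 7.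

Step 3
Reactants: 7 2-(benzyloxy)-2-methylcyclohexane-1,3,5-trione
Product: 8 (4R,5R)-4-(benzyloxy)-5-hydroxy-4-methylcyclohexane-1,3-dione
Conditions: RuCl(p-cymene)[(R,R)-TsDPEN] (1 mol%), HCO2H/Et3N (5:2), DMF, rt
Reagents that add atoms: none
Why: Noyori-type asymmetric transfer hydrogenation should desymmetrize 7, since in each of its two rapidly interconverting mono-enols only the non-enolized carbonyl next to C7 is reducible, the chiral ruthenium hydride selects one enantiotopic carbonyl (C6) and hydride is delivered anti to the C7–O bond, so that C6 (R) and C7 (R) are created together with the C6 hydroxyl cis to the C7 oxygen.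

Step 4
Reactants: 8 (4R,5R)-4-(benzyloxy)-5-hydroxy-4-methylcyclohexane-1,3-dione
Product: 9 (4R,5R)-4,5-dihydroxy-4-methylcyclohexane-1,3-dione
Conditions: H2 (1 atm), Pd/C, EtOAc, rt
Reagents that add atoms: none
Why: Hydrogenolysis of the tertiary benzyl ether frees the C7 hydroxyl before any alkene or alkyne is present and touches no stereocentre.

Step 5
Reactants: 9 (4R,5R)-4,5-dihydroxy-4-methylcyclohexane-1,3-dione
Product: 10 (3aR,7aR)-2,2,7a-trimethyltetrahydro-1,3-benzodioxole-5,7-dione
Conditions: 2-methoxypropene, PPTS (cat.), CH2Cl2, 0 °C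
Reagents that add atoms: 2-methoxypropene (COC(C)=C)
Why: Acid-catalysed transacetalization gives the cis-fused acetonide, which only the cis-diol forms readily, masks both hydroxyls as poor leaving groups and leaves the 1,3-dione free.

Step 6
Reactants: 10 (3aR,7aR)-2,2,7a-trimethyltetrahydro-1,3-benzodioxole-5,7-dione
Product: 11 (3aR,7aR)-5-chloro-2,2,7a-trimethyl-7-oxo-3a,4,7,7a-tetrahydro-1,3-benzodioxole-6-carbaldehyde
Conditions: POCl3, DMF, CH2Cl2, 0 °C to rt; aq. NaOAc
Reagents that add atoms: N,N-dimethylformamide (CN(C)C=O); phosphoryl chloride (O=P(Cl)(Cl)Cl); water (O)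
Why: Vilsmeier–Haack–Arnold haloformylation should formylate the dione carbon C8a and turn the less hindered vinylogous acid oxygen (on C4a, remote from the quaternary C7) into the vinyl chloride, which keeps C8 as the ketone.

Step 7
Reactants: 11 (3aR,7aR)-5-chloro-2,2,7a-trimethyl-7-oxo-3a,4,7,7a-tetrahydro-1,3-benzodioxole-6-carbaldehyde; 12 (3E)-pent-3-en-1-yne
Product: 13 (3aR,7aR)-2,2,7a-trimethyl-7-oxo-5-[(3E)-pent-3-en-1-yn-1-yl]-3a,4,7,7a-tetrahydro-1,3-benzodioxole-6-carbaldehyde
Conditions: PdCl2(PPh3)2 (3 mol%), CuI (5 mol%), Et3N, THF, rt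
Reagents that add atoms: none
Why: Sonogashira coupling of the activated β-chloro enal (a vinylogous acid chloride) with the terminal enyne attaches C4, C3 and the propenyl chain to C4a with the E-olefin unchanged.

Step 8
Reactants: 13 (3aR,7aR)-2,2,7a-trimethyl-7-oxo-5-[(3E)-pent-3-en-1-yn-1-yl]-3a,4,7,7a-tetrahydro-1,3-benzodioxole-6-carbaldehyde
Product: 15 6,7-O-isopropylidene acetal of (6R,7R)-6,7-dihydroxy-7-methyl-3-[(1E)-prop-1-en-1-yl]-6,7-dihydro-1H-isochromen-8(5H)-one, via hydroxymethyl enynone 14 (not isolated)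
Conditions: NaBH4, MeOH/CH2Cl2, −78 °C; then K2CO3, 0 °C to rt
Reagents that add atoms: none
Why: Borohydride at low temperature should reduce the aldehyde (C1) in preference to the hindered conjugated C8 ketone, and the C1 alkoxide then adds 6-endo-dig to the δ-carbon (C3) of the ynenone (intramolecular oxa-Michael hydroalkoxylation), closing the pyran ring as the conjugated 1H-isochromen-8-one.

Step 9
Reactants: 15 6,7-O-isopropylidene acetal of (6R,7R)-6,7-dihydroxy-7-methyl-3-[(1E)-prop-1-en-1-yl]-6,7-dihydro-1H-isochromen-8(5H)-one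
Product: 16 (6R,7R)-6,7-dihydroxy-7-methyl-3-[(1E)-prop-1-en-1-yl]-6,7-dihydro-1H-isochromen-8(5H)-one
Conditions: AcOH/H2O/THF (3:1:1), 40 °C
Reagents that add atoms: none
Why: Mild aqueous acid hydrolyses the acetonide before the acid-labile epoxide exists, and the push-pull (vinylogous ester) pyran is expected to tolerate these conditions.

Step 10
Reactants: 16 (6R,7R)-6,7-dihydroxy-7-methyl-3-[(1E)-prop-1-en-1-yl]-6,7-dihydro-1H-isochromen-8(5H)-one
Product: 17 (6R,7R)-6,7-dihydroxy-7-methyl-3-[(2S,3R)-3-methyloxiran-2-yl]-6,7-dihydro-1H-isochromen-8(5H)-one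
Conditions: D-fructose-derived Shi ketone (30 mol%), KHSO5 (as 2KHSO5·KHSO4·K2SO4), K2CO3, Bu4NHSO4, MeCN/CH2(OMe)2/aq. Na2B4O7, 0 °C
Reagents that add atoms: potassium peroxymonosulfate ([K+].[O-]S(=O)(=O)OO)
Why: Shi epoxidation should oxidize the most remote and most electron-rich olefin of the trienone (the E-propenyl group) through the spiro transition state that gives the usual (R,R)-type face selectivity of trans-olefins, which here is the (2S,3R)-oxirane, while the tetrasubstituted enone and the acceptor-conjugated enol ether are deactivated.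

Step 11
Reactants: 18 2,4-dihydroxy-6-methylbenzoic acid (orsellinic acid)
Product: 20 2,4-bis[(tert-butyldimethylsilyl)oxy]-6-methylbenzoic acid, via tris-silyl compound 19 (not isolated)
Conditions: TBSCl (3.3 equiv), imidazole, DMF, rt; then AcOH/THF/H2O, rt
Reagents that add atoms: tert-butylchlorodimethylsilane (CC(C)(C)[Si](C)(C)Cl)
Why: Exhaustive silylation followed by selective hydrolysis of the labile silyl ester gives the acid with both phenols protected by groups that fluoride removes under near-neutral conditions.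

Step 12
Reactants: 17 (6R,7R)-6,7-dihydroxy-7-methyl-3-[(2S,3R)-3-methyloxiran-2-yl]-6,7-dihydro-1H-isochromen-8(5H)-one; 20 2,4-bis[(tert-butyldimethylsilyl)oxy]-6-methylbenzoic acid
Product: 22 (6R,7R)-7-hydroxy-7-methyl-3-[(2S,3R)-3-methyloxiran-2-yl]-8-oxo-5,6,7,8-tetrahydro-1H-isochromen-6-yl 2,4-bis[(tert-butyldimethylsilyl)oxy]-6-methylbenzoate, via acid chloride 21 (not isolated)
Conditions: 20, 1-chloro-N,N,2-trimethylprop-1-en-1-amine, CH2Cl2, rt; then 17, pyridine, DMAP, 0 °C to rt
Reagents that add atoms: none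
Why: The neutral chloroenamine converts 20 into acid chloride 21, which under nucleophilic catalysis should acylate the secondary C6 hydroxyl in preference to the tertiary C7 hydroxyl without touching any stereocentre.

Step 13
Reactants: 22 (6R,7R)-7-hydroxy-7-methyl-3-[(2S,3R)-3-methyloxiran-2-yl]-8-oxo-5,6,7,8-tetrahydro-1H-isochromen-6-yl 2,4-bis[(tert-butyldimethylsilyl)oxy]-6-methylbenzoate
Product: 23 (6R,7R)-7-hydroxy-7-methyl-3-[(2S,3R)-3-methyloxiran-2-yl]-8-oxo-5,6,7,8-tetrahydro-1H-isochromen-6-yl 2,4-dihydroxy-6-methylbenzoate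
Conditions: Bu4NF, AcOH (1:1), THF, 0 °C
Reagents that add atoms: none
Why: Acetic-acid-buffered fluoride cleaves the two aryl silyl ethers far faster than it can affect the ester, the epoxide or the α-ketol, so the target should be released with all four stereocentres unchanged.

**Compound list**

1 | (2S)-2-(benzyloxy)propanoic acid | C[C@H](OCc1ccccc1)C(=O)O | starting material
2 | 2,2-dimethyl-1,3-dioxane-4,6-dione (Meldrum's acid) | CC1(C)OC(=O)CC(=O)O1 | starting material
3 | 5-[(2S)-2-(benzyloxy)-1-hydroxypropylidene]-2,2-dimethyl-1,3-dioxane-4,6-dione | C[C@H](OCc1ccccc1)C(O)=C1C(=O)OC(C)(C)OC1=O | intermediate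
4 | S-tert-butyl (4S)-4-(benzyloxy)-3-oxopentanethioate | C[C@H](OCc1ccccc1)C(=O)CC(=O)SC(C)(C)C | intermediate
5 | 1-acetylimidazole | CC(=O)n1ccnc1 | starting material
6 | S-tert-butyl 4-(benzyloxy)-4-methyl-3,5-dioxohexanethioate (racemic) | CC(=O)C(C)(OCc1ccccc1)C(=O)CC(=O)SC(C)(C)C | intermediate
7 | 2-(benzyloxy)-2-methylcyclohexane-1,3,5-trione (achiral; present as mono-enol) | CC1(OCc2ccccc2)C(=O)CC(=O)CC1=O | intermediate
8 | (4R,5R)-4-(benzyloxy)-5-hydroxy-4-methylcyclohexane-1,3-dione | O[C@@H]1CC(=O)CC(=O)[C@]1(C)OCc1ccccc1 | intermediate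
9 | (4R,5R)-4,5-dihydroxy-4-methylcyclohexane-1,3-dione | O[C@@H]1CC(=O)CC(=O)[C@]1(C)O | intermediate
10 | (3aR,7aR)-2,2,7a-trimethyltetrahydro-1,3-benzodioxole-5,7-dione | CC1(C)O[C@@H]2CC(=O)CC(=O)[C@]2(C)O1 | intermediate
11 | (3aR,7aR)-5-chloro-2,2,7a-trimethyl-7-oxo-3a,4,7,7a-tetrahydro-1,3-benzodioxole-6-carbaldehyde | CC1(C)O[C@@H]2CC(Cl)=C(C=O)C(=O)[C@]2(C)O1 | intermediate
12 | (3E)-pent-3-en-1-yne | C#C/C=C/C | starting material
13 | (3aR,7aR)-2,2,7a-trimethyl-7-oxo-5-[(3E)-pent-3-en-1-yn-1-yl]-3a,4,7,7a-tetrahydro-1,3-benzodioxole-6-carbaldehyde | CC1(C)O[C@@H]2CC(C#C/C=C/C)=C(C=O)C(=O)[C@]2(C)O1 | intermediate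
14 | (3aR,7aR)-6-(hydroxymethyl)-2,2,7a-trimethyl-5-[(3E)-pent-3-en-1-yn-1-yl]-3a,7a-dihydro-1,3-benzodioxol-7(4H)-one | CC1(C)O[C@@H]2CC(C#C/C=C/C)=C(CO)C(=O)[C@]2(C)O1 | intermediate
15 | 6,7-O-isopropylidene acetal of (6R,7R)-6,7-dihydroxy-7-methyl-3-[(1E)-prop-1-en-1-yl]-6,7-dihydro-1H-isochromen-8(5H)-one | CC1(C)O[C@@H]2CC3=C(COC(/C=C/C)=C3)C(=O)[C@]2(C)O1 | intermediate
16 | (6R,7R)-6,7-dihydroxy-7-methyl-3-[(1E)-prop-1-en-1-yl]-6,7-dihydro-1H-isochromen-8(5H)-one | O[C@@H]1CC2=C(COC(/C=C/C)=C2)C(=O)[C@]1(C)O | intermediate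
17 | (6R,7R)-6,7-dihydroxy-7-methyl-3-[(2S,3R)-3-methyloxiran-2-yl]-6,7-dihydro-1H-isochromen-8(5H)-one | O[C@@H]1CC2=C(COC([C@H]3O[C@@H]3C)=C2)C(=O)[C@]1(C)O | intermediate
18 | 2,4-dihydroxy-6-methylbenzoic acid (orsellinic acid) | Cc1cc(O)cc(O)c1C(=O)O | starting material
19 | tert-butyldimethylsilyl 2,4-bis[(tert-butyldimethylsilyl)oxy]-6-methylbenzoate | Cc1cc(O[Si](C)(C)C(C)(C)C)cc(O[Si](C)(C)C(C)(C)C)c1C(=O)O[Si](C)(C)C(C)(C)C | intermediate
20 | 2,4-bis[(tert-butyldimethylsilyl)oxy]-6-methylbenzoic acid | Cc1cc(O[Si](C)(C)C(C)(C)C)cc(O[Si](C)(C)C(C)(C)C)c1C(=O)O | intermediate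
21 | 2,4-bis[(tert-butyldimethylsilyl)oxy]-6-methylbenzoyl chloride | Cc1cc(O[Si](C)(C)C(C)(C)C)cc(O[Si](C)(C)C(C)(C)C)c1C(=O)Cl | intermediate
22 | (6R,7R)-7-hydroxy-7-methyl-3-[(2S,3R)-3-methyloxiran-2-yl]-8-oxo-5,6,7,8-tetrahydro-1H-isochromen-6-yl 2,4-bis[(tert-butyldimethylsilyl)oxy]-6-methylbenzoate | Cc1cc(O[Si](C)(C)C(C)(C)C)cc(O[Si](C)(C)C(C)(C)C)c1C(=O)O[C@@H]1CC2=C(COC([C@H]3O[C@@H]3C)=C2)C(=O)[C@]1(C)O | intermediate
23 | (6R,7R)-7-hydroxy-7-methyl-3-[(2S,3R)-3-methyloxiran-2-yl]-8-oxo-5,6,7,8-tetrahydro-1H-isochromen-6-yl 2,4-dihydroxy-6-methylbenzoate | Cc1cc(O)cc(O)c1C(=O)O[C@@H]1CC2=C(COC([C@H]3O[C@@H]3C)=C2)C(=O)[C@]1(C)O | target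

**Step count and risks**

Total step count: 13. Longest linear sequence: 12 steps (steps 1 to 10, 12 and 13, from compound 1); step 11 is the side branch.

Steps most likely to fail:

Step 2. What may go wrong: O-acylation or simple proton transfer at the hindered γ-carbon instead of C-acylation, and failure of the second Claisen closure onto the enolized thioester. Fallback, setting out from 4 and returning at 7: the dianion of 4 is added to acetaldehyde (γ-aldol, −78 °C) to give S-tert-butyl 4-(benzyloxy)-5-hydroxy-4-methyl-3-oxohexanethioate F1. Dess–Martin oxidation of F1 gives 6, now isolated. Soft enolization of 6 (MgBr2·OEt2, i-Pr2NEt, CH2Cl2) should then close the ring to 7 by a magnesium-templated thioester Claisen condensation. This replaces the acylation of a tertiary carbanion by an aldol addition and the strongly basic closure by a chelate-controlled one.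

Step 3. What may go wrong: insufficient discrimination between the enantiotopic carbonyls, or hydride delivery syn to the C7–O bond (poor enantio- or diastereoselection). Fallback, setting out from 7 and returning at 8: NaBH4 (MeOH, −78 °C) gives racemic cis-4-(benzyloxy)-5-hydroxy-4-methylcyclohexane-1,3-dione F2. Kinetic resolution with Candida antarctica lipase B and vinyl acetate is expected to acetylate the enantiomer whose carbinol carbon is (R), giving (1R,2R)-2-(benzyloxy)-2-methyl-3,5-dioxocyclohexyl acetate F3. After separation, K2CO3 in MeOH returns 8.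

Step 10. What may go wrong: competing oxidation of the enol ether double bond, poor facial selectivity on the propenyl group, or base-induced retro-aldol cleavage of the dihydroxy ketone at the pH of the epoxidation. Fallback, setting out from 11 and returning at 17, with the oxirane brought in as a building block:
- 11 is deprotected (AcOH/H2O/THF) to (4R,5R)-2-chloro-4,5-dihydroxy-5-methyl-6-oxocyclohex-1-ene-1-carbaldehyde F4.
- Separately, (E)-but-2-en-1-ol undergoes Sharpless asymmetric epoxidation (Ti(Oi-Pr)4, D-(−)-diethyl tartrate, t-BuOOH) to [(2R,3R)-3-methyloxiran-2-yl]methanol F5.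
- Parikh–Doering oxidation of F5 gives (2S,3R)-3-methyloxirane-2-carbaldehyde F6.
- Ohira–Bestmann homologation of F6 (K2CO3, MeOH) gives (2R,3R)-2-ethynyl-3-methyloxirane F7.
- Sonogashira coupling of F4 with F7 (PdCl2(PPh3)2, CuI, Et3N) gives (4R,5R)-4,5-dihydroxy-5-methyl-2-{[(2R,3R)-3-methyloxiran-2-yl]ethynyl}-6-oxocyclohex-1-ene-1-carbaldehyde F8.
- NaBH4 reduction of F8 to (5R,6R)-5,6-dihydroxy-2-(hydroxymethyl)-6-methyl-3-{[(2R,3R)-3-methyloxiran-2-yl]ethynyl}cyclohex-2-en-1-one F9, followed by K2CO3 in MeOH, should close the pyran ring to 17.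

Further compounds
F1 | step 2 | S-tert-butyl 4-(benzyloxy)-5-hydroxy-4-methyl-3-oxohexanethioate (mixture of diastereomers) | CC(O)C(C)(OCc1ccccc1)C(=O)CC(=O)SC(C)(C)C
F2 | step 3 | racemic cis-4-(benzyloxy)-5-hydroxy-4-methylcyclohexane-1,3-dione | OC1CC(=O)CC(=O)C1(C)OCc1ccccc1
F3 | step 3 | (1R,2R)-2-(benzyloxy)-2-methyl-3,5-dioxocyclohexyl acetate | CC(=O)O[C@@H]1CC(=O)CC(=O)[C@]1(C)OCc1ccccc1
F4 | step 10 | (4R,5R)-2-chloro-4,5-dihydroxy-5-methyl-6-oxocyclohex-1-ene-1-carbaldehyde | O[C@@H]1CC(Cl)=C(C=O)C(=O)[C@]1(C)O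
F5 | step 10 | [(2R,3R)-3-methyloxiran-2-yl]methanol | OC[C@H]1O[C@@H]1C
F6 | step 10 | (2S,3R)-3-methyloxirane-2-carbaldehyde | O=C[C@H]1O[C@@H]1C
F7 | step 10 | (2R,3R)-2-ethynyl-3-methyloxirane | C#C[C@H]1O[C@@H]1C
F8 | step 10 | (4R,5R)-4,5-dihydroxy-5-methyl-2-{[(2R,3R)-3-methyloxiran-2-yl]ethynyl}-6-oxocyclohex-1-ene-1-carbaldehyde | O[C@@H]1CC(C#C[C@H]2O[C@@H]2C)=C(C=O)C(=O)[C@]1(C)O
F9 | step 10 | (5R,6R)-5,6-dihydroxy-2-(hydroxymethyl)-6-methyl-3-{[(2R,3R)-3-methyloxiran-2-yl]ethynyl}cyclohex-2-en-1-one | O[C@@H]1CC(C#C[C@H]2O[C@@H]2C)=C(CO)C(=O)[C@]1(C)O
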